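The carbocycle is closed last, between the lactone O–CH carbon (C8) and the ring CH2 (C9). The key step exploits that C8 is a homoallylic carbinol whose CH2 neighbour sits on the tetrasubstituted C5=C10 alkene carrying the C14 methyl. A zerovalent-palladium methylative cyclization of an acyclic allenyl aldehyde forms C8–C9, installs C14, creates the ring alkene and the C8 stereocentre at once, and the new alkoxide closes the cis γ-lactone. The precursor is a 4,5-dienal (aldehyde C8, allene C5=C10=C9) carrying C6, C7 and the (S)-citronellal-derived side chain, assembled on a menthyloxybutenolide by indium allenylation.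

Key step: step 9

Remark: atoms are numbered as in 1,10-seco-eudesmanolides (C1 = side-chain CH2O, C4 = CH(CH3), C5=C10 = ring alkene, C6 = CH–O-isobutyrate, C7/C8 = ring fusion, C9 = ring CH2, C11–C13 = methylene lactone, C14 = ring methyl). (S)-Citronellal and (5R)-5-(l-menthyloxy)furan-2(5H)-one are assumed purchasable.

Step 1
Reactants: 1 (S)-citronellal
Product: 3 (3S)-3,7-dimethyloct-6-en-1-yne, via alkenyl nonaflate 2 (not isolated)
Conditions: C4F9SO2F (NfF), P2-Et phosphazene base, DMF, −30 °C to rt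
Reagents that add atoms: none
Why: Enolizable aldehydes are converted by NfF and a phosphazene base into alkenyl nonaflates that eliminate to the terminal alkyne without adding a carbon (one-pot nonaflation–E2 elimination), so the C4 centre becomes propargylic unchanged.

Step 2
Reactants: 3 (3S)-3,7-dimethyloct-6-en-1-yne
Product: 7 (4S)-1-bromo-4,8-dimethylnon-7-en-2-yne, via lithium acetylide 4 (not isolated), via lithium propargylic alkoxide 5 (not isolated), via propargylic mesylate 6 (not isolated)
Conditions: n-BuLi, THF, −78 °C; (CH2O)n, −78 °C to rt; MsCl, −20 °C; LiBr, rt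
Reagents that add atoms: paraformaldehyde (as formaldehyde), C=O; lithium bromide, [Li+].[Br-]
Why: Acetylide hydroxymethylation, in situ mesylation and Finkelstein-type bromide displacement give the primary propargylic bromide; the stereocentre is not involved.

Step 3
Reactants: 7 (4S)-1-bromo-4,8-dimethylnon-7-en-2-yne
Product: 9 (4S)-7-bromo-4-methylhept-5-yn-1-ol, via ozonide 8 (not isolated)
Conditions: O3, CH2Cl2, −78 °C; then NaBH4, MeOH, −78 to 0 °C
Reagents that add atoms: ozone, O=[O+][O-]
Why: Ozone attacks the electron-rich trisubstituted alkene far faster than the alkyne, and borohydride reduces the ozonide to the primary alcohol (chemoselective ozonolysis with reductive work-up).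

Step 4
Reactants: 10 (5R)-5-[(1R,2S,5R)-menthyloxy]furan-2(5H)-one
Product: 12 (3S,4R,5R)-3-[(dimethylamino)methyl]-4-ethenyl-5-(menthyloxy)oxolan-2-one, via bromomagnesium lactone enolate 11 (not isolated)
Conditions: CH2=CHMgBr, CuBr·SMe2 (10 mol%), THF, −78 °C; then CH2=NMe2+ I−, −78 °C to rt
Reagents that add atoms: vinylmagnesium bromide, C=C[Mg]Br; Eschenmoser's salt, C=[N+](C)C.[I-]
Why: Copper-catalysed conjugate addition of the vinyl Grignard occurs anti to the menthyloxy group, fixing C7, and the enolate is trapped by the iminium salt anti to the new vinyl group (tandem 1,4-addition–Mannich reaction).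

Step 5
Reactants: 12 (3S,4R,5R)-3-[(dimethylamino)methyl]-4-ethenyl-5-(menthyloxy)oxolan-2-one
Product: 14 (3S,4S,5R)-3-[(dimethylamino)methyl]-5-(menthyloxy)-2-oxooxolane-4-carbaldehyde trifluoroacetate salt, via ozonide trifluoroacetate 13 (not isolated)
Conditions: CF3CO2H (1.05 equiv), CH2Cl2; O3, −78 °C; then Me2S, −78 °C to rt; used at once
Reagents that add atoms: ozone, O=[O+][O-]; trifluoroacetic acid, OC(=O)C(F)(F)F
Why: With the amine masked as its ammonium salt, ozonolysis with Me2S work-up cleaves only the vinyl group to the C6 aldehyde, whose α-centre C7 stays thermodynamically locked trans to the acetal substituent.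

Step 6
Reactants: 14 lactone aldehyde trifluoroacetate; 9 (4S)-7-bromo-4-methylhept-5-yn-1-ol
Product: 16 (3S,4S,5R)-3-[(dimethylamino)methyl]-4-[(1S,3S)-2-ethenylidene-1,6-dihydroxy-3-methylhexyl]-5-(menthyloxy)oxolan-2-one, via propargylindium dibromide 15 (not isolated)
Conditions: indium powder, THF–H2O (1:1), rt; then aq NaHCO3
Reagents that add atoms: none
Why: The propargylindium reagent from 9 adds through its substituted γ-carbon (Barbier-type SE2′ allenylation) to give the α-allenyl carbinol, and Felkin–Anh attack anti to the C7–C8 bond should set C6 as S.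

Step 7
Reactants: 16 allenyl carbinol diol
Product: 17 bis(triethylsilyl) ether of 16 (C1–O and C6–O silylated)
Conditions: Et3SiOTf, 2,6-lutidine, CH2Cl2, −78 to 0 °C
Reagents that add atoms: triethylsilyl triflate, CC[Si](CC)(CC)OS(=O)(=O)C(F)(F)F
Why: Silyl triflate silylation covers both hydroxyls and gives a C6 ether that cannot ionize under palladium and whose bulk later steers the ring closure.

Step 8
Reactants: 17 bis(triethylsilyl) ether
Product: 18 methyl (2S,3S,4S,6S)-2-[(dimethylamino)methyl]-5-ethenylidene-3-formyl-6-methyl-4,9-bis(triethylsilyloxy)nonanoate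
Conditions: K2CO3 (0.2 equiv), MeOH, −10 to 0 °C; AcOH quench; used at once
Reagents that add atoms: methanol, CO
Why: Methoxide opens the activated pseudo-ester at C12 and the hemiacetal alkoxide released at C8 collapses to the free aldehyde and menthol (transesterification of an acylal).

Step 9
Reactants: 18 allenyl aldehyde methyl ester
Product: 21 (3S,3aS,4S,7aR)-3-[(dimethylamino)methyl]-4-hydroxy-5-[(2S)-5-hydroxypentan-2-yl]-6-methyl-3a,4,7,7a-tetrahydro-1-benzofuran-2(3H)-one, via cyclized hydroxy ester 19 (not isolated), via bis-silyl lactone 20 (not isolated)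
Conditions: Pd(PPh3)4 (10 mol%), (MeBO)3, MeOH–1,4-dioxane, 80 °C; then AcOH–THF–H2O (3:1:1), rt
Reagents that add atoms: trimethylboroxine, CB1OB(C)OB(C)O1
Why: Zerovalent palladium bound to the terminal C10=C9 π-bond attacks the aldehyde carbon through C9 (anti-Wacker-type oxidative addition) to give a C10 alkenylpalladium alkoxide; the alkoxide-activated methylboron transfers CH3 to palladium and reductive elimination forges C10–C14, leaving the C5=C10 alkene. The closest known reaction type is the palladium-catalysed alkylative or arylative cyclization of 4,5-dienals with organoboron reagents to 3-substituted cyclohex-3-enols. The carbocycle closes in a 6-endo mode (bonding at C5 would need a cyclobutane), the cis-hydroxy ester then lactonizes 5-exo-trig with loss of methanol, and the acid stage removes both silyl ethers. C8 is set by the C6/C7 centres: allylic 1,2-strain against the C5 side chain holds the bulky C6 silyloxy group pseudoaxial, so the trans C7 appendage is pseudoaxial too and the aldehyde reacts with its oxygen pseudoequatorial, which is the 7,8-cis, 6,8-anti relationship required. The step needs chemoselectivity against ionization at C6 and against proto-depalladation; the non-leaving silyl ether at C6 and an excess of trimethylboroxine are chosen to secure both.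

Step 10
Reactants: 21 lactone diol
Product: 22 1,6-di-O-isobutyrate of 21
Conditions: (i-PrCO)2O, Et3N, DMAP, CH2Cl2, 0 °C to rt
Reagents that add atoms: isobutyric anhydride, CC(C)C(=O)OC(=O)C(C)C
Why: DMAP-catalysed acylation esterifies the primary C1 and the hindered allylic C6 hydroxyl while the acrylate is still masked as the Mannich base.

Step 11
Reactants: 22 di-isobutyrate Mannich base
Product: 24 target compound (CNP0509808.1), via trimethylammonium iodide 23 (not isolated)
Conditions: MeI, acetone, rt; then aq NaHCO3, EtOAc, rt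
Reagents that add atoms: none
Why: Quaternization of the amine and E1cB loss of trimethylamine under bicarbonate unveil the α-methylene lactone (Mannich-base elimination) without touching the esters or any stereocentre.

Compound list
1 | (S)-citronellal | O=CC[C@@H](C)CCC=C(C)C | starting material
2 | (3S)-3,7-dimethylocta-1,6-dien-1-yl nonaflate (E/Z) | FC(F)(F)C(F)(F)C(F)(F)C(F)(F)S(=O)(=O)OC=C[C@@H](C)CCC=C(C)C | intermediate
3 | (3S)-3,7-dimethyloct-6-en-1-yne | C#C[C@@H](C)CCC=C(C)C | intermediate
4 | lithium acetylide of 3 | [Li]C#C[C@@H](C)CCC=C(C)C | intermediate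
5 | lithium (4S)-4,8-dimethylnon-7-en-2-yn-1-olate | [Li+].[O-]CC#C[C@@H](C)CCC=C(C)C | intermediate
6 | (4S)-4,8-dimethylnon-7-en-2-yn-1-yl methanesulfonate | CS(=O)(=O)OCC#C[C@@H](C)CCC=C(C)C | intermediate
7 | (4S)-1-bromo-4,8-dimethylnon-7-en-2-yne | BrCC#C[C@@H](C)CCC=C(C)C | intermediate
8 | 1,2,4-trioxolane (ozonide) of 7 | BrCC#C[C@@H](C)CCC1OOC(C)(C)O1 | intermediate
9 | (4S)-7-bromo-4-methylhept-5-yn-1-ol | BrCC#C[C@@H](C)CCCO | intermediate
10 | (5R)-5-[(1R,2S,5R)-menthyloxy]furan-2(5H)-one | O=C1C=C[C@H](O[C@@H]2C[C@H](C)CC[C@H]2C(C)C)O1 | starting material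
11 | bromomagnesium enolate of the 4-vinyl lactone | Br[Mg]OC1=C[C@@H](C=C)[C@H](O[C@@H]2C[C@H](C)CC[C@H]2C(C)C)O1 | intermediate
12 | (3S,4R,5R)-3-[(dimethylamino)methyl]-4-ethenyl-5-(menthyloxy)oxolan-2-one | CN(C)C[C@H]1C(=O)O[C@@H](O[C@@H]2C[C@H](C)CC[C@H]2C(C)C)[C@@H]1C=C | intermediate
13 | ozonide of 12, trifluoroacetate salt | C[NH+](C)C[C@H]1C(=O)O[C@@H](O[C@@H]2C[C@H](C)CC[C@H]2C(C)C)[C@@H]1C3OOCO3.[O-]C(=O)C(F)(F)F | intermediate
14 | (3S,4S,5R)-3-[(dimethylamino)methyl]-5-(menthyloxy)-2-oxooxolane-4-carbaldehyde, trifluoroacetate salt | C[NH+](C)C[C@H]1C(=O)O[C@@H](O[C@@H]2C[C@H](C)CC[C@H]2C(C)C)[C@@H]1C=O.[O-]C(=O)C(F)(F)F | intermediate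
15 | [(4S)-7-hydroxy-4-methylhept-2-yn-1-yl]indium dibromide | Br[In](Br)CC#C[C@@H](C)CCCO | intermediate
16 | (3S,4S,5R)-3-[(dimethylamino)methyl]-4-[(1S,3S)-2-ethenylidene-1,6-dihydroxy-3-methylhexyl]-5-(menthyloxy)oxolan-2-one | CN(C)C[C@H]1C(=O)O[C@@H](O[C@@H]2C[C@H](C)CC[C@H]2C(C)C)[C@@H]1[C@H](O)C(=C=C)[C@@H](C)CCCO | intermediate
17 | bis(triethylsilyl) ether of 16 | CN(C)C[C@H]1C(=O)O[C@@H](O[C@@H]2C[C@H](C)CC[C@H]2C(C)C)[C@@H]1[C@H](O[Si](CC)(CC)CC)C(=C=C)[C@@H](C)CCCO[Si](CC)(CC)CC | intermediate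
18 | methyl (2S,3S,4S,6S)-2-[(dimethylamino)methyl]-5-ethenylidene-3-formyl-6-methyl-4,9-bis(triethylsilyloxy)nonanoate | COC(=O)[C@H](CN(C)C)[C@H](C=O)[C@H](O[Si](CC)(CC)CC)C(=C=C)[C@@H](C)CCCO[Si](CC)(CC)CC | intermediate
19 | cyclized hydroxy ester (cyclohexenol with C8–OH cis to the C7 appendage, both silyl ethers intact) | COC(=O)[C@H](CN(C)C)[C@@H]1[C@H](O)CC(C)=C([C@@H](C)CCCO[Si](CC)(CC)CC)[C@H]1O[Si](CC)(CC)CC | intermediate
20 | bis(triethylsilyl) ether of 21 | CN(C)C[C@H]1C(=O)O[C@@H]2CC(C)=C([C@@H](C)CCCO[Si](CC)(CC)CC)[C@@H](O[Si](CC)(CC)CC)[C@H]12 | intermediate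
21 | (3S,3aS,4S,7aR)-3-[(dimethylamino)methyl]-4-hydroxy-5-[(2S)-5-hydroxypentan-2-yl]-6-methyl-3a,4,7,7a-tetrahydro-1-benzofuran-2(3H)-one | CN(C)C[C@H]1C(=O)O[C@@H]2CC(C)=C([C@@H](C)CCCO)[C@@H](O)[C@H]12 | intermediate
22 | 1,6-di-O-isobutyrate of 21 | CN(C)C[C@H]1C(=O)O[C@@H]2CC(C)=C([C@@H](C)CCCOC(=O)C(C)C)[C@@H](OC(=O)C(C)C)[C@H]12 | intermediate
23 | trimethylammonium iodide of 22 | C[N+](C)(C)C[C@H]1C(=O)O[C@@H]2CC(C)=C([C@@H](C)CCCOC(=O)C(C)C)[C@@H](OC(=O)C(C)C)[C@H]12.[I-] | intermediate
24 | target, 1,6-di-O-isobutyrylbritannilactone (CNP0509808.1) | C=C1C(=O)O[C@@H]2CC(C)=C([C@@H](C)CCCOC(=O)C(C)C)[C@@H](OC(=O)C(C)C)[C@H]12 | target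

Total step count: 11. Longest linear sequence: 9 steps (steps 1, 2, 3, 6, 7, 8, 9, 10, 11 from (S)-citronellal).

Steps most likely to fail

Step 9. The allene may attack the other face of the aldehyde, giving the C8 epimer, whose hydroxy ester cannot close the cis-fused lactone; slow methyl transfer is a second concern. The fallback sets out from 18. The palladium cyclization is run without the acid stage and the 8-epimeric hydroxy methyl ester F1 is isolated. Its methyl ester is cleaved with Me3SnOH (1,2-dichloroethane, 60 °C) to the 8-epimeric hydroxy acid F2. Mitsunobu lactonization (PPh3, DIAD, THF, 0 °C) then closes the ring with inversion at C8 and comes back to 20, which the AcOH–THF–H2O treatment of step 9 converts into 21.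

Step 6. Bond formation may leak to the CH2 terminus, giving the homopropargylic alcohol, and 1,2-induction may erode in the aqueous medium. The fallback sets out from 3 and uses a Lewis-acid Sakurai-type SE2′ addition, which can only give the allenyl carbinol.
- Alkyne 3 is deprotonated (n-BuLi) and alkylated with Me3SiCH2I to (4S)-trimethyl(4,8-dimethylnon-7-en-2-yn-1-yl)silane F3.
- Ozonolysis and NaBH4 as in step 3 give (4S)-4-methyl-7-(trimethylsilyl)hept-5-yn-1-ol F4.
- Et3SiCl and imidazole give its triethylsilyl ether F5.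
- F5 is added to aldehyde 14 with BF3·OEt2 (CH2Cl2, −78 °C) under non-chelating Felkin–Anh control to give the C1-silylated allenyl carbinol F6.
- Et3SiOTf and 2,6-lutidine silylate C6–OH and come back to 17.

Step 8. The base may epimerize C7 of the freed α-branched aldehyde and cleave the primary silyl ether. The fallback sets out from 16 and unmasks C8 under acid instead.
- i-Pr3SiOTf and 2,6-lutidine give the bis(triisopropylsilyl) ether F7.
- Aqueous CF3CO2H in THF hydrolyses the acylal to the 5-hydroxy lactone (pseudo-acid) F8.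
- F8 reacts through its open aldehyde–acid form under the palladium and trimethylboroxine conditions of step 9; the hydroxy acid lactonizes spontaneously to the bis(triisopropylsilyl) lactone F9.
- HF·pyridine in THF removes the silyl groups and comes back to 21.

Further compounds
F1 | step 9 | 8-epimer of hydroxy ester 19 (C8–OH trans to the C7 appendage) | COC(=O)[C@H](CN(C)C)[C@@H]1[C@@H](O)CC(C)=C([C@@H](C)CCCO[Si](CC)(CC)CC)[C@H]1O[Si](CC)(CC)CC
F2 | step 9 | 8-epimeric hydroxy acid from F1 | OC(=O)[C@H](CN(C)C)[C@@H]1[C@@H](O)CC(C)=C([C@@H](C)CCCO[Si](CC)(CC)CC)[C@H]1O[Si](CC)(CC)CC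
F3 | step 6 | (4S)-trimethyl(4,8-dimethylnon-7-en-2-yn-1-yl)silane | C[Si](C)(C)CC#C[C@@H](C)CCC=C(C)C
F4 | step 6 | (4S)-4-methyl-7-(trimethylsilyl)hept-5-yn-1-ol | C[Si](C)(C)CC#C[C@@H](C)CCCO
F5 | step 6 | triethylsilyl ether of F4 | C[Si](C)(C)CC#C[C@@H](C)CCCO[Si](CC)(CC)CC
F6 | step 6 | allenyl carbinol 16 with C1–O triethylsilylated and C6–OH free | CN(C)C[C@H]1C(=O)O[C@@H](O[C@@H]2C[C@H](C)CC[C@H]2C(C)C)[C@@H]1[C@H](O)C(=C=C)[C@@H](C)CCCO[Si](CC)(CC)CC
F7 | step 8 | bis(triisopropylsilyl) ether of 16 | CN(C)C[C@H]1C(=O)O[C@@H](O[C@@H]2C[C@H](C)CC[C@H]2C(C)C)[C@@H]1[C@H](O[Si](C(C)C)(C(C)C)C(C)C)C(=C=C)[C@@H](C)CCCO[Si](C(C)C)(C(C)C)C(C)C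
F8 | step 8 | 5-hydroxy lactone (pseudo-acid) from F7, lactol centre unassigned | CN(C)C[C@H]1C(=O)OC(O)[C@@H]1[C@H](O[Si](C(C)C)(C(C)C)C(C)C)C(=C=C)[C@@H](C)CCCO[Si](C(C)C)(C(C)C)C(C)C
F9 | step 8 | bis(triisopropylsilyl) ether of 21 | CN(C)C[C@H]1C(=O)O[C@@H]2CC(C)=C([C@@H](C)CCCO[Si](C(C)C)(C(C)C)C(C)C)[C@@H](O[Si](C(C)C)(C(C)C)C(C)C)[C@H]12
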